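**Retrosynthetic overview**
1. Target ⇒ 5-bromo-2,3-dihydrobenzofuran + (E)-propenyl pinacol boronate (Suzuki); the acid-sensitive propenyl group goes on last and bromine is its inert placeholder.
2. Key disconnection: the C2–O bond of the dihydrofuran ring ⇒ an (E)-2-hydroxy-α-methylstilbene; forward, one enantioselective acid-catalysed hydroalkoxylation forms this bond and sets C2 and C3 (trans).
3. Stilbene ⇒ 4-bromo-2-iodo-6-methoxyphenol + (E)-isoelemicin (Heck, C3–C3a bond).
4. (E)-Isoelemicin ⇒ 5-bromo-1,2,3-trimethoxybenzene + the same propenyl boronate; the iodophenol ⇒ 4-bromo-2-methoxyphenol.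
5. Ring order: ring A (trimethoxyphenyl) and ring B (benzo ring) are bought; the dihydrofuran ring is the only ring made, in step 4, by C–O bond formation.

The sense of induction of acid A in step 4 cannot be predicted with certainty; the enantiomer of the acid that leads to the (2R,3R) series is assigned by the first run.

Acid A = IDPi, the imidodiphosphorimidate Brønsted acid HN[P(=NSO2CF3)(O2Ar*)]2, where each O2Ar* is the same enantiomer of 3,3'-bis[3,5-bis(trifluoromethyl)phenyl]-1,1'-binaphthalene-2,2'-diolate.

**Route**

Step 1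
Reactants: 1 5-bromo-1,2,3-trimethoxybenzene; 2 (E)-4,4,5,5-tetramethyl-2-(prop-1-en-1-yl)-1,3,2-dioxaborolane (trans-1-propenylboronic acid pinacol ester)
Product: 3 (E)-isoelemicin, 1,2,3-trimethoxy-5-[(E)-prop-1-en-1-yl]benzene
Conditions: Pd(dppf)Cl2 (3 mol %), K2CO3, 1,4-dioxane/H2O (4:1), 80 °C
Reagents that add atoms: none
Why: Suzuki–Miyaura coupling of an aryl bromide and an alkenyl boronate transfers the propenyl group with retention of its E geometry; no stereocentre is formed.

Step 2
Reactants: 4 4-bromo-2-methoxyphenol
Product: 5 4-bromo-2-iodo-6-methoxyphenol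
Conditions: NIS (1.05 equiv), TsOH·H2O (10 mol %), MeCN, 0 °C to rt
Reagents that add atoms: N-iodosuccinimide, O=C1CCC(=O)N1I
Why: Electrophilic aromatic iodination; the hydroxyl group directs iodine to its only free ortho position because the para position carries bromine; no stereocentre is formed.

Step 3
Reactants: 5 4-bromo-2-iodo-6-methoxyphenol; 3 (E)-isoelemicin
Product: 6 4-bromo-2-methoxy-6-[(1E)-1-(3,4,5-trimethoxyphenyl)prop-1-en-2-yl]phenol (rings A and B trans across the double bond)
Conditions: Pd(OAc)2 (5 mol %), n-Bu4NCl (1 equiv), NaOAc (2.5 equiv), DMF, 100 °C, 3 (2 equiv)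
Reagents that add atoms: none
Why: Mizoroki–Heck reaction under ligand-free Jeffery conditions: palladium inserts into the carbon–iodine bond only, syn carbopalladation puts ring B on the methyl-bearing carbon and palladium on the benzylic carbon, and syn β-hydride elimination of the only available hydrogen gives the trisubstituted E alkene; no stereocentre is formed.

Step 4
Reactants: 6 4-bromo-2-methoxy-6-[(1E)-1-(3,4,5-trimethoxyphenyl)prop-1-en-2-yl]phenol
Product: 7 (2R,3R)-5-bromo-7-methoxy-3-methyl-2-(3,4,5-trimethoxyphenyl)-2,3-dihydro-1-benzofuran (2,3-trans)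
Conditions: acid A (5 mol %, the appropriate enantiomer), 4 Å molecular sieves, cyclohexane/CHCl3 (3:1), 0 °C to rt
Reagents that add atoms: none
Why: Proposed new method: an enantioselective Brønsted acid catalysed hydroalkoxylation of a 2-hydroxy-α-methylstilbene, in which the confined chiral acid A, hydrogen-bonded to the phenol, protonates the alkene at C3 on one enantioface (this sets C3) and the phenol oxygen then captures the developing 3,4,5-trimethoxybenzylic cation at C2 anti to the C3 methyl group (this forms the C2–O bond, closes the dihydrofuran ring and sets C2 trans to C3, as in acid-mediated SN1 closures of 1,2-diarylpropan-1-ols), while protonation at C2 is reversible and non-productive because the tertiary cation on the twisted, bromine-deactivated ring B cannot close a five-membered ring, and no atom of 6 is lost; the closest known reaction types are the IDPi-catalysed asymmetric intramolecular hydroalkoxylation of unactivated alkenes to tetrahydrofurans and the racemic acid- or light-induced cyclisation of 2-hydroxystilbenes to 2-aryl-2,3-dihydrobenzofurans.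

Step 5
Reactants: 7 (2R,3R)-5-bromo-7-methoxy-3-methyl-2-(3,4,5-trimethoxyphenyl)-2,3-dihydro-1-benzofuran; 2 (E)-4,4,5,5-tetramethyl-2-(prop-1-en-1-yl)-1,3,2-dioxaborolane
Product: 8 (2R,3R)-7-methoxy-3-methyl-5-[(E)-prop-1-en-1-yl]-2-(3,4,5-trimethoxyphenyl)-2,3-dihydro-1-benzofuran (CNP0219898.1)
Conditions: Pd(dppf)Cl2 (5 mol %), K2CO3, 1,4-dioxane/H2O (4:1), 80 °C
Reagents that add atoms: none
Why: Suzuki–Miyaura coupling at the only carbon–bromine bond transfers the E-propenyl group with retention; the C2 and C3 stereocentres take no part and are stable to mild aqueous base, so they are carried through unchanged.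

**Compound list**
1 | 5-bromo-1,2,3-trimethoxybenzene | COc1cc(Br)cc(OC)c1OC | starting material
2 | (E)-4,4,5,5-tetramethyl-2-(prop-1-en-1-yl)-1,3,2-dioxaborolane | C/C=C/B1OC(C)(C)C(C)(C)O1 | starting material
3 | (E)-isoelemicin, 1,2,3-trimethoxy-5-[(E)-prop-1-en-1-yl]benzene | C/C=C/c1cc(OC)c(OC)c(OC)c1 | intermediate
4 | 4-bromo-2-methoxyphenol | COc1cc(Br)ccc1O | starting material
5 | 4-bromo-2-iodo-6-methoxyphenol | COc1cc(Br)cc(I)c1O | intermediate
6 | 4-bromo-2-methoxy-6-[(1E)-1-(3,4,5-trimethoxyphenyl)prop-1-en-2-yl]phenol | COc1cc(Br)cc(/C(C)=C/c2cc(OC)c(OC)c(OC)c2)c1O | intermediate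
7 | (2R,3R)-5-bromo-7-methoxy-3-methyl-2-(3,4,5-trimethoxyphenyl)-2,3-dihydro-1-benzofuran | Brc1cc(OC)c2c(c1)[C@@H](C)[C@H](c1cc(OC)c(OC)c(OC)c1)O2 | intermediate
8 | (2R,3R)-7-methoxy-3-methyl-5-[(E)-prop-1-en-1-yl]-2-(3,4,5-trimethoxyphenyl)-2,3-dihydro-1-benzofuran | C/C=C/c1cc(OC)c2c(c1)[C@@H](C)[C@H](c1cc(OC)c(OC)c(OC)c1)O2 | target

**Step count**
Total: 5 steps. Longest linear sequence: 4 steps (steps 1, 3, 4, 5; equally steps 2, 3, 4, 5). No protecting groups are used.

**Three steps most likely to fail**

Step 4 (the new reaction) is the most likely to fail. Protonation may go mainly to C2, the ee may be low, or re-ionisation of 7 at C2 followed by loss of the C3 proton may erode it. The fallback uses known chemistry, sets out from 6 and comes back at 7. Asymmetric hydroboration of 6 with monoisopinocampheylborane (IpcBH2 made from (+)-α-pinene, 2.5 equiv, THF, −25 °C; the phenol consumes one equivalent) is followed by oxidation in the same flask with NaBO3·4H2O. This adds H and OH syn across the E alkene, with boron on the less substituted benzylic carbon, and gives (1R,2R)-2-(5-bromo-2-hydroxy-3-methoxyphenyl)-1-(3,4,5-trimethoxyphenyl)propan-1-ol F3. The borane from (−)-α-pinene is taken if the first run gives the mirror-image alcohol, and the ee is raised by crystallisation. TsOH·H2O (10 mol %) in CH2Cl2 at 0 °C then ionises the benzylic alcohol and the phenol closes the ring anti to the methyl group (SN1 cycloetherification), which gives 7 with the methyl-bearing centre untouched.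

Step 3 is the second risk. The alkene is internal and electron-rich, so the Heck reaction may be slow and may give the 1,1-diaryl regioisomer, double-bond isomers or a little direct oxyarylation. The fallback sets out from 1 (5 is used again) and comes back at 6. Sonogashira coupling of 1 with propyne (Pd(PPh3)2Cl2, CuI, Et3N, DMF, 60 °C, sealed tube) gives 1,2,3-trimethoxy-5-(prop-1-yn-1-yl)benzene F1. Copper-catalysed syn hydroboration (CuCl, NaOt-Bu, Xantphos, B2pin2, MeOH, THF, rt) places boron on the methyl-bearing carbon and gives (Z)-4,4,5,5-tetramethyl-2-[1-(3,4,5-trimethoxyphenyl)prop-1-en-2-yl]-1,3,2-dioxaborolane F2. Suzuki–Miyaura coupling of F2 with 5 (Pd(dppf)Cl2, K2CO3, 1,4-dioxane/H2O, 60 °C, iodide-selective) gives 6 with retention, so regio- and stereochemistry no longer depend on the insertion and elimination events of the Heck reaction.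

Step 5 is the third risk. It is run on the most valuable intermediate, the bromide is electron-rich and may add slowly to palladium, and boronate 2 may protodeboronate. The fallback sets out from 7 and comes back at 8. Bromine–lithium exchange (n-BuLi, THF, −78 °C) and a DMF quench give (2R,3R)-7-methoxy-3-methyl-2-(3,4,5-trimethoxyphenyl)-2,3-dihydro-1-benzofuran-5-carbaldehyde F4. Julia–Kocienski ethylidenation (5-(ethylsulfonyl)-1-phenyl-1H-tetrazole, KN(SiMe3)2, DME, −60 °C to rt) then gives 8; it is E-selective for electron-rich aryl aldehydes, and any Z isomer is removed on AgNO3-impregnated silica.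

**Further compounds**
F1 | step 3 | 1,2,3-trimethoxy-5-(prop-1-yn-1-yl)benzene | CC#Cc1cc(OC)c(OC)c(OC)c1
F2 | step 3 | (Z)-4,4,5,5-tetramethyl-2-[1-(3,4,5-trimethoxyphenyl)prop-1-en-2-yl]-1,3,2-dioxaborolane | C/C(=C\c1cc(OC)c(OC)c(OC)c1)B1OC(C)(C)C(C)(C)O1
F3 | step 4 | (1R,2R)-2-(5-bromo-2-hydroxy-3-methoxyphenyl)-1-(3,4,5-trimethoxyphenyl)propan-1-ol | C[C@H](c1cc(Br)cc(OC)c1O)[C@@H](O)c1cc(OC)c(OC)c(OC)c1
F4 | step 5 | (2R,3R)-7-methoxy-3-methyl-2-(3,4,5-trimethoxyphenyl)-2,3-dihydro-1-benzofuran-5-carbaldehyde | O=Cc1cc(OC)c2c(c1)[C@@H](C)[C@H](c1cc(OC)c(OC)c(OC)c1)O2
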